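**Remarks (assumptions)**
- The SMILES is read as (−)-epiafzelechin-(4β→6)-(−)-epicatechin 3-O-gallate: upper unit (2R,3R,4S), 2,3-cis-3,4-trans; lower unit (2R,3R).
- In step 4 the ProPhenol antipode that delivers the (R)-carbinol is to be used; it is taken to be (R,R)-ProPhenol, and the mirror ligand would be used if the sense proves opposite.
- 1-(Benzyloxy)-4-ethynylbenzene and 3,4,5-tris(benzyloxy)benzoic acid are taken as purchasable; dimethyldioxirane is used as a freshly made acetone solution (from acetone and KHSO5).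

**Retrosynthetic overview**
1. Target 22 ⇐ global hydrogenolysis of the deca-O-benzyl tribromide 21 (ten benzyl ethers and three C–Br caps).
2. 21 ⇐ one-flask domino of cis-epoxy alcohol 13 with bromine-capped (−)-epicatechin gallate 18: O1–C2 closure of the upper pyran ring C, then C4–C6 arylation.
3. Enabling feature: in the upper unit the ring-A phenol oxygen O1 is 1,5-related to benzylic C2, which carries the para-oxygenated ring B, so a C2–C3 cis-epoxide opens at C2 in a 6-endo mode; C4 is benzylic to ring A and ortho-related to O1, so its hydroxyl is a latent cation for the interflavan bond.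
4. 13 ⇐ hydroxyl-directed epoxidation of Z-allylic alcohol 10 ⇐ semihydrogenation ⇐ asymmetric alkynylation of aldehyde 7 with alkyne 8 (the carbinol relays chirality to the epoxide and is then erased at C4); 18 ⇐ (−)-epicatechin by benzylation, C8 bromination and galloylation.
5. Ring order: the lower unit's rings come intact from epicatechin, upper rings A and B are bought as arenes, and upper ring C is the only ring made, in the key step.

Key step: step 11

**Route**

Step 1
Reactants: 1 2,4,6-trihydroxybenzaldehyde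
Product: 3 4,6-bis(benzyloxy)-2-hydroxybenzaldehyde
Conditions: BnBr (2.1 equiv), K2CO3 (2.2 equiv), DMF, 0 °C → rt
Reagents that add atoms: benzyl bromide 2, BrCc1ccccc1
Why: Williamson O-benzylation in which the hydroxyl hydrogen-bonded to the formyl group is the least reactive, so two equivalents should leave exactly that phenol free.

Step 2
Reactants: 3 4,6-bis(benzyloxy)-2-hydroxybenzaldehyde
Product: 5 4,6-bis(benzyloxy)-3,5-dibromo-2-hydroxybenzaldehyde
Conditions: NBS (2.1 equiv), MeCN, 0 °C → rt, dark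
Reagents that add atoms: N-bromosuccinimide 4, O=C1CCC(=O)N1Br
Why: Electrophilic aromatic bromination at the only two free ring positions, both ortho/para to oxygen, installs the caps for the future C6 and C8 of the upper ring A.

Step 3
Reactants: 5 4,6-bis(benzyloxy)-3,5-dibromo-2-hydroxybenzaldehyde
Product: 7 4,6-bis(benzyloxy)-3,5-dibromo-2-[(triisopropylsilyl)oxy]benzaldehyde
Conditions: TIPSOTf, 2,6-lutidine, CH2Cl2, 0 °C
Reagents that add atoms: triisopropylsilyl triflate 6, CC(C)[Si](OS(=O)(=O)C(F)(F)F)(C(C)C)C(C)C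
Why: Phenol silylation with a silyl triflate, reactive enough for the flanked phenol, masks the oxygen that must stay silent until the epoxide is in place, and the bulky silyl group resists migration to the later alkoxide.

Step 4
Reactants: 7 4,6-bis(benzyloxy)-3,5-dibromo-2-[(triisopropylsilyl)oxy]benzaldehyde; 8 1-(benzyloxy)-4-ethynylbenzene
Product: 9 (R)-1-{4,6-bis(benzyloxy)-3,5-dibromo-2-[(triisopropylsilyl)oxy]phenyl}-3-[4-(benzyloxy)phenyl]prop-2-yn-1-ol
Conditions: 8 (2.8 equiv), Me2Zn (2.9 equiv), (R,R)-ProPhenol (20 mol%), Ph3P=O (40 mol%), toluene, 0 °C → rt; aq NH4Cl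
Reagents that add atoms: none
Why: Catalytic enantioselective alkynylzinc addition to an aryl aldehyde (dinuclear zinc ProPhenol catalysis) should set the (R)-carbinol centre by face-selective delivery of the alkynyl group within the chiral dizinc pocket.

Step 5
Reactants: 9 (R)-propargylic alcohol
Product: 10 (R,Z)-1-{4,6-bis(benzyloxy)-3,5-dibromo-2-[(triisopropylsilyl)oxy]phenyl}-3-[4-(benzyloxy)phenyl]prop-2-en-1-ol
Conditions: H2 (1 atm), Pd/CaCO3 poisoned with Pb(OAc)2 (Lindlar catalyst), quinoline, EtOAc, rt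
Reagents that add atoms: none
Why: Lindlar semihydrogenation adds hydrogen syn to the alkyne and should stop at the Z-alkene, with aryl bromides, benzyl ethers and the silyl ether untouched.

Step 6
Reactants: 10 (R,Z)-allylic alcohol
Product: 12 (S)-{4,6-bis(benzyloxy)-3,5-dibromo-2-[(triisopropylsilyl)oxy]phenyl}{(2R,3S)-3-[4-(benzyloxy)phenyl]oxiran-2-yl}methanol (cis-epoxide, threo to the carbinol)
Conditions: dimethyldioxirane (1.3 equiv, acetone solution), CH2Cl2, −30 → 0 °C
Reagents that add atoms: dimethyldioxirane 11, CC1(C)OO1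
Why: Hydroxyl-directed dioxirane epoxidation in which allylic 1,3-strain of the Z-alkene holds the carbinol hydrogen in the alkene plane, so oxygen should be delivered to the face syn to the hydrogen-bonding hydroxyl and anti to the bulky aryl group (threo), giving the (2R,3S)-oxirane under neutral conditions that spare the acid-labile epoxide.

Step 7
Reactants: 12 silyl-protected epoxy alcohol
Product: 13 (S)-[4,6-bis(benzyloxy)-3,5-dibromo-2-hydroxyphenyl]{(2R,3S)-3-[4-(benzyloxy)phenyl]oxiran-2-yl}methanol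
Conditions: TBAF/AcOH (1:1, 1.2 equiv), THF, −20 °C; pH 7 buffer; used at once
Reagents that add atoms: none
Why: Fluoride-mediated cleavage of the aryl silyl ether, buffered with acetic acid so that the phenol stays protonated and base-induced 5-exo opening of the epoxide is avoided.

Step 8
Reactants: 14 (−)-epicatechin
Product: 15 5,7,3',4'-tetra-O-benzyl-(−)-epicatechin
Conditions: BnBr (4.4 equiv), K2CO3, DMF, 0 °C → rt
Reagents that add atoms: benzyl bromide 2, BrCc1ccccc1
Why: Williamson O-benzylation of the four phenols under carbonate base, which does not deprotonate the secondary 3-hydroxyl.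

Step 9
Reactants: 15 5,7,3',4'-tetra-O-benzyl-(−)-epicatechin
Product: 16 8-bromo-5,7,3',4'-tetra-O-benzyl-(−)-epicatechin
Conditions: NBS (1.0 equiv), CH2Cl2, −40 °C → rt
Reagents that add atoms: N-bromosuccinimide 4, O=C1CCC(=O)N1Br
Why: Electrophilic aromatic bromination goes to C8, the more accessible and more nucleophilic ring-A position, and so caps the site that would otherwise outcompete C6.

Step 10
Reactants: 16 8-bromo-5,7,3',4'-tetra-O-benzyl-(−)-epicatechin; 17 3,4,5-tris(benzyloxy)benzoic acid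
Product: 18 8-bromo-5,7,3',4'-tetra-O-benzyl-(−)-epicatechin 3-O-(3,4,5-tri-O-benzylgallate)
Conditions: DCC, DMAP (cat.), CH2Cl2, rt
Reagents that add atoms: none
Why: Steglich esterification acylates the only free hydroxyl with retention at C3, so the gallate is in place before the fragments are joined.

Step 11
Reactants: 13 cis-epoxy alcohol with free ring-A phenol; 18 bromine-capped epicatechin gallate
Product: 21 protected tribromo dimer [6,8-dibromo-5,7,4'-tri-O-benzylepiafzelechin-(4β→6)-8-bromo-5,7,3',4'-tetra-O-benzylepicatechin 3-O-(3,4,5-tri-O-benzylgallate)], via flavan-3,4-diol 19 (not isolated), via C4 benzylic cation 20 (not isolated)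
Conditions: 18 (1.5 equiv), BF3·OEt2 (0.5 equiv), 4 Å MS, CH2Cl2, −78 °C (30 min) → 0 °C
Reagents that add atoms: none
Why: At −78 °C BF3 activates the cis-epoxide of 13 and the ring-A phenol oxygen attacks the benzylic epoxide carbon in an SN2-like 6-endo-tet opening (closest known reaction type: acid-catalysed 6-endo cyclisation of o-(2,3-epoxy-3-arylpropyl)phenols to flavan-3-ols), which closes pyran ring C and gives diol 19. On warming, the 4-hydroxyl of 19, benzylic and ortho-related to the ring oxygen, ionises to the benzopyranyl cation 20, which C6 of 18 traps in a Friedel–Crafts alkylation (closest known reaction type: Lewis-acid condensation of flavan-3,4-diols or 4-alkoxyflavans with bromine-capped flavan-3-ol nucleophiles). C2 is set by inversion of the (S)-epoxide carbon and C3 is carried over from the epoxide, hence 2,3-cis; C4 is set under substrate control because 18 approaches the planar cation anti to the pseudoaxial 3-hydroxyl (3,4-trans, 4β), so the carbinol configuration of 13 no longer matters once it has relayed chirality to the epoxide. The step needs 6-endo over 5-exo opening, secured by the cation-stabilising 4-benzyloxyphenyl group on the attacked carbon; ring closure before C4 ionisation, secured by the temperature staging and the greater basicity and strain of the epoxide; attack through C6 only, secured by the C8 bromine of 18; and no self-condensation, secured by the bromines at C6 and C8 of the electrophile.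

Step 12
Reactants: 21 protected tribromo dimer
Product: 22 (−)-epiafzelechin-(4β→6)-(−)-epicatechin 3-O-gallate (target)
Conditions: H2 (1 atm), Pd(OH)2/C, Et3N (3.5 equiv), THF/MeOH/H2O, rt
Reagents that add atoms: none
Why: Catalytic hydrogenolysis should cleave the ten benzyl ethers and, with amine as acid scavenger, the three aryl C–Br bonds, while the gallate ester, the interflavan bond and all five stereocentres are not touched.

**Compound list**
1 | 2,4,6-trihydroxybenzaldehyde | O=Cc1c(O)cc(O)cc1O | starting material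
2 | benzyl bromide | BrCc1ccccc1 | starting material (reagent)
3 | 4,6-bis(benzyloxy)-2-hydroxybenzaldehyde | O=Cc1c(O)cc(OCc2ccccc2)cc1OCc1ccccc1 | intermediate
4 | N-bromosuccinimide | O=C1CCC(=O)N1Br | starting material (reagent)
5 | 4,6-bis(benzyloxy)-3,5-dibromo-2-hydroxybenzaldehyde | O=Cc1c(O)c(Br)c(OCc2ccccc2)c(Br)c1OCc1ccccc1 | intermediate
6 | triisopropylsilyl triflate | CC(C)[Si](OS(=O)(=O)C(F)(F)F)(C(C)C)C(C)C | starting material (reagent)
7 | 4,6-bis(benzyloxy)-3,5-dibromo-2-[(triisopropylsilyl)oxy]benzaldehyde | O=Cc1c(O[Si](C(C)C)(C(C)C)C(C)C)c(Br)c(OCc2ccccc2)c(Br)c1OCc1ccccc1 | intermediate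
8 | 1-(benzyloxy)-4-ethynylbenzene | C#Cc1ccc(OCc2ccccc2)cc1 | starting material
9 | (R)-1-{4,6-bis(benzyloxy)-3,5-dibromo-2-[(triisopropylsilyl)oxy]phenyl}-3-[4-(benzyloxy)phenyl]prop-2-yn-1-ol | O[C@H](C#Cc1ccc(OCc2ccccc2)cc1)c1c(O[Si](C(C)C)(C(C)C)C(C)C)c(Br)c(OCc2ccccc2)c(Br)c1OCc1ccccc1 | intermediate
10 | (R,Z)-1-{4,6-bis(benzyloxy)-3,5-dibromo-2-[(triisopropylsilyl)oxy]phenyl}-3-[4-(benzyloxy)phenyl]prop-2-en-1-ol | O[C@H](/C=C\c1ccc(OCc2ccccc2)cc1)c1c(O[Si](C(C)C)(C(C)C)C(C)C)c(Br)c(OCc2ccccc2)c(Br)c1OCc1ccccc1 | intermediate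
11 | dimethyldioxirane | CC1(C)OO1 | starting material (reagent, freshly made acetone solution)
12 | (S)-{4,6-bis(benzyloxy)-3,5-dibromo-2-[(triisopropylsilyl)oxy]phenyl}{(2R,3S)-3-[4-(benzyloxy)phenyl]oxiran-2-yl}methanol | O[C@H]([C@H]1O[C@H]1c1ccc(OCc2ccccc2)cc1)c1c(O[Si](C(C)C)(C(C)C)C(C)C)c(Br)c(OCc2ccccc2)c(Br)c1OCc1ccccc1 | intermediate
13 | (S)-[4,6-bis(benzyloxy)-3,5-dibromo-2-hydroxyphenyl]{(2R,3S)-3-[4-(benzyloxy)phenyl]oxiran-2-yl}methanol | O[C@H]([C@H]1O[C@H]1c1ccc(OCc2ccccc2)cc1)c1c(O)c(Br)c(OCc2ccccc2)c(Br)c1OCc1ccccc1 | intermediate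
14 | (−)-epicatechin, (2R,3R) | O[C@@H]1Cc2c(O)cc(O)cc2O[C@@H]1c1ccc(O)c(O)c1 | starting material
15 | 5,7,3',4'-tetra-O-benzyl-(−)-epicatechin | O[C@@H]1Cc2c(OCc3ccccc3)cc(OCc3ccccc3)cc2O[C@@H]1c1ccc(OCc2ccccc2)c(OCc2ccccc2)c1 | intermediate
16 | 8-bromo-5,7,3',4'-tetra-O-benzyl-(−)-epicatechin | O[C@@H]1Cc2c(OCc3ccccc3)cc(OCc3ccccc3)c(Br)c2O[C@@H]1c1ccc(OCc2ccccc2)c(OCc2ccccc2)c1 | intermediate
17 | 3,4,5-tris(benzyloxy)benzoic acid | O=C(O)c1cc(OCc2ccccc2)c(OCc2ccccc2)c(OCc2ccccc2)c1 | starting material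
18 | 8-bromo-5,7,3',4'-tetra-O-benzyl-(−)-epicatechin 3-O-(3,4,5-tri-O-benzylgallate) | O=C(O[C@@H]1Cc2c(OCc3ccccc3)cc(OCc3ccccc3)c(Br)c2O[C@@H]1c1ccc(OCc2ccccc2)c(OCc2ccccc2)c1)c1cc(OCc2ccccc2)c(OCc2ccccc2)c(OCc2ccccc2)c1 | intermediate
19 | (2R,3R,4S)-5,7-bis(benzyloxy)-2-[4-(benzyloxy)phenyl]-6,8-dibromochromane-3,4-diol (2,3-cis-3,4-trans) | O[C@H]1c2c(OCc3ccccc3)c(Br)c(OCc3ccccc3)c(Br)c2O[C@H](c2ccc(OCc3ccccc3)cc2)[C@@H]1O | intermediate (not isolated)
20 | (2R,3R)-5,7-bis(benzyloxy)-2-[4-(benzyloxy)phenyl]-6,8-dibromo-3-hydroxychroman-4-ylium | [CH+]1c2c(OCc3ccccc3)c(Br)c(OCc3ccccc3)c(Br)c2O[C@H](c2ccc(OCc3ccccc3)cc2)[C@@H]1O | intermediate (not isolated)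
21 | 6,8-dibromo-5,7,4'-tri-O-benzylepiafzelechin-(4β→6)-8-bromo-5,7,3',4'-tetra-O-benzylepicatechin 3-O-(3,4,5-tri-O-benzylgallate); upper unit (2R,3R,4S), lower unit (2R,3R) | O=C(O[C@@H]1Cc2c(OCc3ccccc3)c([C@H]3c4c(OCc5ccccc5)c(Br)c(OCc5ccccc5)c(Br)c4O[C@H](c4ccc(OCc5ccccc5)cc4)[C@@H]3O)c(OCc3ccccc3)c(Br)c2O[C@@H]1c1ccc(OCc2ccccc2)c(OCc2ccccc2)c1)c1cc(OCc2ccccc2)c(OCc2ccccc2)c(OCc2ccccc2)c1 | intermediate
22 | (−)-epiafzelechin-(4β→6)-(−)-epicatechin 3-O-gallate; upper unit (2R,3R,4S), lower unit (2R,3R) | O=C(O[C@@H]1Cc2c(cc(O)c([C@H]3c4c(O)cc(O)cc4O[C@H](c4ccc(O)cc4)[C@@H]3O)c2O)O[C@@H]1c1ccc(O)c(O)c1)c1cc(O)c(O)c(O)c1 | target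

**Step count and risks**
Total steps: 12. Longest linear sequence: 9 (steps 1–7, 11, 12).

Steps most likely to fail:

1. Step 11. Ionisation at C4, or SN1-type opening of the epoxide, may outrun the concerted ring closure under the Lewis acid. That would give intermolecular capture of an open-chain cation and erosion of the C2 configuration. Ionisation of the bromine-deactivated ring A may also be sluggish. Fallback, setting out from 13: the epoxide opening is run alone with pyridinium p-toluenesulfonate (cat.) in CH2Cl2 at −20 °C and diol 19 is isolated. Acid-catalysed exchange of its benzylic 4-hydroxyl with 2-ethoxyethanol (camphorsulfonic acid cat., CH2Cl2, 0 °C) should give the 4β-(2-ethoxyethoxy)flavan-3-ol F1. This defined electrophile is then condensed with 18 under TMSOTf (cat.) at −78 °C, and the route is rejoined at 21.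

2. Step 6. The electron-rich cis-epoxide may solvolyse or rearrange (Meinwald-type) during formation and isolation. Fallback, setting out from 10: the silyl ether is cleaved first (TBAF/AcOH, THF, −20 °C) to the free-phenol Z-allylic alcohol F2. F2 is then epoxidised with dimethyldioxirane at −40 °C and treated in the same flask with pyridinium p-toluenesulfonate, so the epoxide is consumed by 6-endo cyclisation as it forms. The route is rejoined at 19, which is isolated and taken through the second stage of step 11 (18, BF3·OEt2) to 21.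

3. Step 4. Addition to the doubly ortho-substituted, electron-rich aldehyde may be slow and poorly enantioselective. Fallback, setting out from 7: the lithium acetylide of 8 (n-BuLi, THF, −78 °C) is added to give the racemic propargylic alcohol F3. F3 is oxidised with MnO2 in CH2Cl2 to the ynone F4. F4 is reduced by asymmetric transfer hydrogenation with RuCl[(S,S)-TsDPEN](p-cymene) in i-PrOH (or the catalyst antipode, whichever gives the (R)-alcohol), and the route is rejoined at 9.

Further compounds
F1 | step 11 | (2R,3R,4S)-5,7-bis(benzyloxy)-2-[4-(benzyloxy)phenyl]-6,8-dibromo-4-(2-ethoxyethoxy)chroman-3-ol | CCOCCO[C@H]1c2c(OCc3ccccc3)c(Br)c(OCc3ccccc3)c(Br)c2O[C@H](c2ccc(OCc3ccccc3)cc2)[C@@H]1O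
F2 | step 6 | (R,Z)-1-[4,6-bis(benzyloxy)-3,5-dibromo-2-hydroxyphenyl]-3-[4-(benzyloxy)phenyl]prop-2-en-1-ol | O[C@H](/C=C\c1ccc(OCc2ccccc2)cc1)c1c(O)c(Br)c(OCc2ccccc2)c(Br)c1OCc1ccccc1
F3 | step 4 | racemic 1-{4,6-bis(benzyloxy)-3,5-dibromo-2-[(triisopropylsilyl)oxy]phenyl}-3-[4-(benzyloxy)phenyl]prop-2-yn-1-ol | OC(C#Cc1ccc(OCc2ccccc2)cc1)c1c(O[Si](C(C)C)(C(C)C)C(C)C)c(Br)c(OCc2ccccc2)c(Br)c1OCc1ccccc1
F4 | step 4 | 1-{4,6-bis(benzyloxy)-3,5-dibromo-2-[(triisopropylsilyl)oxy]phenyl}-3-[4-(benzyloxy)phenyl]prop-2-yn-1-one | O=C(C#Cc1ccc(OCc2ccccc2)cc1)c1c(O[Si](C(C)C)(C(C)C)C(C)C)c(Br)c(OCc2ccccc2)c(Br)c1OCc1ccccc1
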